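**Plan**

Numbering used throughout: C1 methyl-bearing fusion carbon, C2 and C3 ring CH2, C4 isopropyl carbinol, C5 fusion CH, C6 ester-bearing CH, C7 CH2, C8 methyl-bearing alkene carbon, C9 alkene CH, C10 ketone carbon.
Cuts, in retrosynthetic order: the C6–O ester bond; C8=C9 of the seven-membered ring (aldol–elimination of a C10 methyl ketone onto a C8 ketal); the C4–isopropyl bond; then C1–C10 and C5–C6 in one operation.
Enabling feature: in the five-membered ring, C4–C5–C1 is the carbonyl, α- and β-carbon of 3-methylcyclopent-2-enone, so C10 can enter at C1 as a 1-silylvinyl nucleophile (a masked acetyl group) and C6 at C5 as an aldehyde.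
Forward order: the cyclopentane is bought as the enone; the three-component step attaches both side chains; isopropyl is added at C4; the vinylsilane is unmasked to the acetyl group; the seven-membered ring closes last; the C6 hydroxyl is esterified.
Stereochemistry: C1 from the chiral copper–carbene catalyst; C5 and C6 from the aldol (aldehyde anti to the silylvinyl group, chair transition state of the ring (E)-enolate); C4 from attack of the isopropyl reagent anti to the C5 side chain.

Key step: step 4

Assumption: the carbene precursor is whichever enantiomer of 2-[trans-3-(2,6-diethylphenyl)-4,5-diphenyl-4,5-dihydro-1H-imidazol-3-ium-1-yl]benzenesulfonate gives the (S) configuration at C1; the sense of induction is not predicted here.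

**Route**

Step 1
Reactants: 1 ethyl acetoacetate
Product: 2 ethyl (2-methyl-1,3-dioxolan-2-yl)acetate
Conditions: HOCH2CH2OH (1.5 equiv), p-toluenesulfonic acid (1 mol%), toluene, reflux, azeotropic removal of water
Reagents that add atoms: ethylene glycol, OCCO
Why: Acid-catalysed ketalisation of the ketone of a β-keto ester is a standard protection that leaves the ester untouched.

Step 2
Reactants: 2 ethyl (2-methyl-1,3-dioxolan-2-yl)acetate
Product: 3 (2-methyl-1,3-dioxolan-2-yl)acetaldehyde
Conditions: i-Bu2AlH (1.05 equiv), CH2Cl2, −78 °C; aq. potassium sodium tartrate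
Reagents that add atoms: none
Why: Partial reduction of an ester with i-Bu2AlH at low temperature should stop at the aluminium hemiacetal and release the aldehyde on neutral work-up, with the ketal unaffected; the aldehyde is used fresh.

Step 3
Reactants: 4 ethynyltrimethylsilane
Product: 5 diisobutyl[1-(trimethylsilyl)vinyl]aluminium (used as the solution obtained)
Conditions: i-Bu2AlH (1.0 equiv), hexanes/THF 5:1, 55 °C, 2 h
Reagents that add atoms: diisobutylaluminium hydride, CC(C)C[AlH]CC(C)C
Why: Hydroalumination of a silylacetylene in the presence of THF should place aluminium on the silicon-bearing carbon, giving the geminal silyl alkenylalane.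

Step 4
Reactants: 6 3-methylcyclopent-2-en-1-one; 5 diisobutyl[1-(trimethylsilyl)vinyl]aluminium; 3 (2-methyl-1,3-dioxolan-2-yl)acetaldehyde
Product: 8 (2S,3S)-2-[(1S)-1-hydroxy-2-(2-methyl-1,3-dioxolan-2-yl)ethyl]-3-methyl-3-[1-(trimethylsilyl)ethenyl]cyclopentan-1-one, via aluminium enolate 7 (not isolated)
Conditions: Cu(OTf)2 (5 mol%), chiral imidazolinium sulfonate (5 mol%), 5 (1.2 equiv), THF, −78 °C; then 3 (1.5 equiv), −78 → −40 °C; aq. potassium sodium tartrate
Reagents that add atoms: none
Why: The alane deprotonates the imidazolinium salt and reduces the divalent copper salt, and the resulting monovalent copper–carbene complex takes over the 1-silylvinyl group and adds it 1,4 to C1 of 6, leaving the aluminium enolate 7, which adds through C5 to aldehyde 3 in a closed six-membered transition state. The closest known reaction type is the carbene–copper-catalysed enantioselective conjugate addition of silyl-substituted alkenylaluminium reagents to β-substituted cyclic enones, combined with the aldol trapping of aluminium enolates known from copper-catalysed organoaluminium additions. No ring is closed; the bonds C1–C10 and C5–C6 and three stereocentres are formed. C1 is set by the chiral carbene ligand, C5 by approach of the aldehyde to the enolate face opposite the bulky silylvinyl group on the neighbouring quaternary carbon (C6 ends up cis to the C1 methyl), and C6 by the chair transition state of the ring-locked (E)-enolate with the aldehyde chain equatorial, which leads to the anti aldol. The step needs 1,4- over 1,2-addition, transfer of alkenyl in preference to isobutyl, and aldol capture faster than addition of leftover alane to the aldehyde; the β-methyl enone with the copper catalyst, the faster transfer of sp2 groups, and a small excess of 5 at low temperature should secure these. The neutral tartrate work-up should keep the β-hydroxy ketone from retro-aldol cleavage and the ketal intact.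

Step 5
Reactants: 8 aldol product
Product: 9 (2S,3S)-3-methyl-2-[(1S)-2-(2-methyl-1,3-dioxolan-2-yl)-1-(triethylsilyloxy)ethyl]-3-[1-(trimethylsilyl)ethenyl]cyclopentan-1-one
Conditions: Et3SiCl (1.5 equiv), imidazole (3 equiv), DMF, 0 °C → rt
Reagents that add atoms: chlorotriethylsilane, CC[Si](CC)(CC)Cl
Why: Silylation of the secondary C6 hydroxyl under mildly basic conditions should block retro-aldol cleavage in the next step and leave the ketal and vinylsilane untouched.

Step 6
Reactants: 9 silyl-protected aldol
Product: 10 (1R,2S,3S)-3-methyl-2-[(1S)-2-(2-methyl-1,3-dioxolan-2-yl)-1-(triethylsilyloxy)ethyl]-1-(propan-2-yl)-3-[1-(trimethylsilyl)ethenyl]cyclopentan-1-ol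
Conditions: i-PrMgCl (3 equiv), CeCl3 (3 equiv, dried), THF, −78 → −20 °C; aq. NH4Cl
Reagents that add atoms: isopropylmagnesium chloride, CC(C)[Mg]Cl
Why: The organocerium reagent is nucleophilic but weakly basic, so 1,2-addition to the hindered, enolisable C4 ketone should outrun enolisation and β-elimination, and attack on the cyclopentanone face anti to the adjacent C5 side chain places isopropyl trans and hydroxyl cis to C6 as in the target.

Step 7
Reactants: 10 tertiary alcohol
Product: 11 (1R,2S,3S)-3-[1,2-dihydroxy-1-(trimethylsilyl)ethyl]-3-methyl-2-[(1S)-2-(2-methyl-1,3-dioxolan-2-yl)-1-(triethylsilyloxy)ethyl]-1-(propan-2-yl)cyclopentan-1-ol (both C10 epimers)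
Conditions: OsO4 (5 mol%), N-methylmorpholine N-oxide (2 equiv), acetone/H2O 4:1, rt
Reagents that add atoms: osmium tetroxide, O=[Os](=O)(=O)=O; N-methylmorpholine N-oxide, C[N+]1([O-])CCOCC1; water, O
Why: Catalytic osmium tetroxide dihydroxylation of the only alkene should give the α,β-dihydroxysilane under neutral conditions that spare the ketal and silyl ether, and the new C10 centre is removed again in step 8.

Step 8
Reactants: 11 α,β-dihydroxysilane
Product: 12 1-{(1S,2S,3R)-3-hydroxy-1-methyl-2-[(1S)-2-(2-methyl-1,3-dioxolan-2-yl)-1-(triethylsilyloxy)ethyl]-3-(propan-2-yl)cyclopentyl}ethan-1-one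
Conditions: KH (4 equiv), THF, 0 °C → rt; AcOH, 0 °C
Reagents that add atoms: none
Why: Base-induced Peterson elimination (the primary alkoxide attacks silicon and trimethylsilanolate leaves) should give the enolate of the C10 methyl ketone regiospecifically, which is protonated on quenching; no aqueous acid is involved, so the C8 ketal survives.

Step 9
Reactants: 12 methyl ketone
Product: 13 bis(trimethylsilyl) derivative of 12 (trimethylsilyl enol ether C10(OSiMe3)=C9H2 and trimethylsilyl ether at C4)
Conditions: lithium diisopropylamide (2.5 equiv), THF, −78 °C; Me3SiCl (4 equiv), Et3N, −78 → 0 °C; pentane, cold aq. NaHCO3; used crude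
Reagents that add atoms: chlorotrimethylsilane, C[Si](C)(C)Cl
Why: Because C1 is quaternary the acetyl group can enolise only towards C9, so kinetic deprotonation and O-silylation should give a single silyl enol ether while the C4 alkoxide is capped as its trimethylsilyl ether.

Step 10
Reactants: 13 silyl enol ether
Product: 15 (1R,3aS,8S,8aS)-3a,6-dimethyl-1-(propan-2-yl)-8-(triethylsilyloxy)-1-(trimethylsilyloxy)-2,3,3a,7,8,8a-hexahydroazulen-4(1H)-one, via cyclised alkoxy ketone 14 (not isolated)
Conditions: Me3SiOTf (0.3 equiv), 2,6-di-tert-butylpyridine (0.1 equiv), CH2Cl2, −78 → −30 °C; then DBU (3 equiv), 0 °C → rt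
Reagents that add atoms: none
Why: The silyl triflate should open the dioxolane to a C8 oxocarbenium ion that is attacked by C9 of the silyl enol ether in an intramolecular Mukaiyama aldol-type addition to a ketal (a favoured 7-(enolendo)-exo-trig closure), and DBU then removes the 2-silyloxyethoxy group of 14 by E1cB elimination to place C8=C9 in conjugation with C10.

Step 11
Reactants: 15 bis-silylated enone
Product: 16 (1R,3aS,8S,8aS)-1,8-dihydroxy-3a,6-dimethyl-1-(propan-2-yl)-2,3,3a,7,8,8a-hexahydroazulen-4(1H)-one
Conditions: HF·pyridine, pyridine/THF, 0 °C → rt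
Reagents that add atoms: none
Why: Buffered fluoride should cleave the trimethylsilyl ether at C4 and the triethylsilyl ether at C6 without strong base, which avoids vinylogous elimination of the C6 oxygen from the enone.

Step 12
Reactants: 16 dihydroxy enone; 17 4-methoxybenzoyl chloride
Product: 18 (1R,3aS,8S,8aS)-1-hydroxy-3a,6-dimethyl-4-oxo-1-(propan-2-yl)-1,2,3,3a,4,7,8,8a-octahydroazulen-8-yl 4-methoxybenzoate
Conditions: Et3N (2 equiv), DMAP (0.2 equiv), CH2Cl2, 0 °C → rt
Reagents that add atoms: none
Why: DMAP-catalysed acylation should occur only at the secondary C6 hydroxyl, the tertiary C4 hydroxyl being too hindered, and no stereocentre is touched.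

**Compound list**

1 | ethyl acetoacetate | CCOC(=O)CC(C)=O | starting material
2 | ethyl (2-methyl-1,3-dioxolan-2-yl)acetate | CCOC(=O)CC1(C)OCCO1 | intermediate
3 | (2-methyl-1,3-dioxolan-2-yl)acetaldehyde | CC1(CC=O)OCCO1 | intermediate
4 | ethynyltrimethylsilane | C#C[Si](C)(C)C | starting material
5 | diisobutyl[1-(trimethylsilyl)vinyl]aluminium | C=C([Si](C)(C)C)[Al](CC(C)C)CC(C)C | intermediate
6 | 3-methylcyclopent-2-en-1-one | CC1=CC(=O)CC1 | starting material
7 | diisobutyl{[(3S)-3-methyl-3-[1-(trimethylsilyl)ethenyl]cyclopent-1-en-1-yl]oxy}aluminium (formed in the flask) | CC(C)C[Al](CC(C)C)OC1=C[C@@](C)(C(=C)[Si](C)(C)C)CC1 | intermediate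
8 | (2S,3S)-2-[(1S)-1-hydroxy-2-(2-methyl-1,3-dioxolan-2-yl)ethyl]-3-methyl-3-[1-(trimethylsilyl)ethenyl]cyclopentan-1-one | O[C@@H](CC1(C)OCCO1)[C@@H]2[C@@](C)(C(=C)[Si](C)(C)C)CCC2=O | intermediate
9 | (2S,3S)-3-methyl-2-[(1S)-2-(2-methyl-1,3-dioxolan-2-yl)-1-(triethylsilyloxy)ethyl]-3-[1-(trimethylsilyl)ethenyl]cyclopentan-1-one | CC[Si](CC)(CC)O[C@@H](CC1(C)OCCO1)[C@@H]2[C@@](C)(C(=C)[Si](C)(C)C)CCC2=O | intermediate
10 | (1R,2S,3S)-3-methyl-2-[(1S)-2-(2-methyl-1,3-dioxolan-2-yl)-1-(triethylsilyloxy)ethyl]-1-(propan-2-yl)-3-[1-(trimethylsilyl)ethenyl]cyclopentan-1-ol | CC[Si](CC)(CC)O[C@@H](CC1(C)OCCO1)[C@@H]2[C@@](C)(C(=C)[Si](C)(C)C)CC[C@@]2(O)C(C)C | intermediate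
11 | (1R,2S,3S)-3-[1,2-dihydroxy-1-(trimethylsilyl)ethyl]-3-methyl-2-[(1S)-2-(2-methyl-1,3-dioxolan-2-yl)-1-(triethylsilyloxy)ethyl]-1-(propan-2-yl)cyclopentan-1-ol, both epimers at the silyl carbinol carbon | CC[Si](CC)(CC)O[C@@H](CC1(C)OCCO1)[C@@H]2[C@@](C)(C(O)(CO)[Si](C)(C)C)CC[C@@]2(O)C(C)C | intermediate
12 | 1-{(1S,2S,3R)-3-hydroxy-1-methyl-2-[(1S)-2-(2-methyl-1,3-dioxolan-2-yl)-1-(triethylsilyloxy)ethyl]-3-(propan-2-yl)cyclopentyl}ethan-1-one | CC[Si](CC)(CC)O[C@@H](CC1(C)OCCO1)[C@@H]2[C@@](C)(C(C)=O)CC[C@@]2(O)C(C)C | intermediate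
13 | bis(trimethylsilyl) derivative of 12: trimethylsilyl enol ether of the acetyl group and trimethylsilyl ether of the C4 hydroxyl, same spatial arrangement as 12 | CC[Si](CC)(CC)O[C@@H](CC1(C)OCCO1)[C@@H]2[C@@](C)(C(=C)O[Si](C)(C)C)CC[C@@]2(O[Si](C)(C)C)C(C)C | intermediate
14 | cyclised β-alkoxy ketone (formed in the flask): seven-membered ring closed at C8–C9, C8 bearing methyl and 2-(trimethylsilyloxy)ethoxy (both C8 epimers), C10 ketone, C4 OSiMe3, C6 OSiEt3 | CC[Si](CC)(CC)O[C@H]1CC(C)(OCCO[Si](C)(C)C)CC(=O)[C@@]2(C)CC[C@@](O[Si](C)(C)C)(C(C)C)[C@H]12 | intermediate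
15 | (1R,3aS,8S,8aS)-3a,6-dimethyl-1-(propan-2-yl)-8-(triethylsilyloxy)-1-(trimethylsilyloxy)-2,3,3a,7,8,8a-hexahydroazulen-4(1H)-one | CC[Si](CC)(CC)O[C@H]1CC(C)=CC(=O)[C@@]2(C)CC[C@@](O[Si](C)(C)C)(C(C)C)[C@H]12 | intermediate
16 | (1R,3aS,8S,8aS)-1,8-dihydroxy-3a,6-dimethyl-1-(propan-2-yl)-2,3,3a,7,8,8a-hexahydroazulen-4(1H)-one | O[C@H]1CC(C)=CC(=O)[C@@]2(C)CC[C@@](O)(C(C)C)[C@H]12 | intermediate
17 | 4-methoxybenzoyl chloride | COc1ccc(C(Cl)=O)cc1 | starting material
18 | (1R,3aS,8S,8aS)-1-hydroxy-3a,6-dimethyl-4-oxo-1-(propan-2-yl)-1,2,3,3a,4,7,8,8a-octahydroazulen-8-yl 4-methoxybenzoate | COc1ccc(C(=O)O[C@H]2CC(C)=CC(=O)[C@@]3(C)CC[C@@](O)(C(C)C)[C@H]23)cc1 | target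

**Step count and risks**

Total steps: 12. Longest linear sequence: 11 steps (steps 1, 2 and 4 to 12, from ethyl acetoacetate).

Most likely to fail:

Step 4. The crowded aluminium enolate may be captured by the aldehyde slowly or with erosion of the anti relationship, and leftover alane may transfer its alkenyl group to the aldehyde. Fallback: the conjugate addition of 5 to 6 is run alone and the enolate 7 is silylated in the flask with Me3SiOTf to give the trimethylsilyl enol ether F1, which is isolated. MeLi in THF at 0 °C then releases the regiodefined lithium enolate F2, and this is treated at −78 °C with aldehyde 3 in a separate, chair-controlled lithium aldol addition. The route is rejoined at compound 8.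

Step 10. The oxocarbenium ion may lose a proton to an enol ether or be captured by a neighbouring oxygen faster than the entropically costly seven-membered ring closes. Fallback, setting out from silyl enol ether 13: bromination with N-bromosuccinimide in THF at −78 °C should give the α-bromo ketone F5. Pyridinium p-toluenesulfonate in wet acetone should remove the dioxolane and the C4 trimethylsilyl ether to give the bromo diketone F6. SmI2 (2.2 equiv) in THF at −78 °C should then generate the samarium enolate at C9 only, where the bromine sits, and an intramolecular Reformatsky reaction onto the C8 ketone should close the ring to the β-hydroxy ketone F7. Dehydration with catalytic p-toluenesulfonic acid in benzene should give the enone F8, and HF·pyridine as in step 11 brings the material back to compound 16.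

Step 8. At the crowded C10 the elimination may be slow, or silicon may migrate from carbon to the tertiary oxygen and the carbanion be protonated; the osmylation one step earlier may also be sluggish. Fallback, setting out from vinylsilane 10 and bypassing 11: iododesilylation with N-iodosuccinimide in MeCN at 0 °C (2,6-lutidine buffer) should give the 1-iodovinyl compound F3. After deprotonation of the C4 hydroxyl with MeLi, iodine–lithium exchange with t-BuLi in Et2O at −78 °C and quenching with B(OMe)3 should give the alkenylboronate F4. Oxidation in the same flask with NaBO3·4H2O in THF/H2O should deliver the methyl ketone through its enol, rejoining the route at compound 12.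

**Further compounds**

F1 | step 4 | trimethyl{[(3S)-3-methyl-3-[1-(trimethylsilyl)ethenyl]cyclopent-1-en-1-yl]oxy}silane | C[Si](C)(C)OC1=C[C@@](C)(C(=C)[Si](C)(C)C)CC1
F2 | step 4 | lithium (3S)-3-methyl-3-[1-(trimethylsilyl)ethenyl]cyclopent-1-en-1-olate | [Li]OC1=C[C@@](C)(C(=C)[Si](C)(C)C)CC1
F3 | step 8 | 1-iodovinyl analogue of 10 (iodine in place of the trimethylsilyl group at C10) | CC[Si](CC)(CC)O[C@@H](CC1(C)OCCO1)[C@@H]2[C@@](C)(C(I)=C)CC[C@@]2(O)C(C)C
F4 | step 8 | dimethyl alkenylboronate from F3 (B(OMe)2 at C10) | CC[Si](CC)(CC)O[C@@H](CC1(C)OCCO1)[C@@H]2[C@@](C)(C(=C)B(OC)OC)CC[C@@]2(O[H])C(C)C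
F5 | step 10 | α-bromo ketone from 13 (C10 ketone, C9 CH2Br, C4 OSiMe3, dioxolane intact) | CC[Si](CC)(CC)O[C@@H](CC1(C)OCCO1)[C@@H]2[C@@](C)(C(=O)CBr)CC[C@@]2(O[Si](C)(C)C)C(C)C
F6 | step 10 | bromo diketone (C8 ketone freed, C4 hydroxyl free) | CC[Si](CC)(CC)O[C@@H](CC(C)=O)[C@@H]1[C@@](C)(C(=O)CBr)CC[C@@]1(O)C(C)C
F7 | step 10 | seven-membered β-hydroxy ketone (C8 tertiary hydroxyl, both C8 epimers) | CC[Si](CC)(CC)O[C@H]1CC(C)(O)CC(=O)[C@@]2(C)CC[C@@](O)(C(C)C)[C@H]12
F8 | step 10 | (1R,3aS,8S,8aS)-1-hydroxy-3a,6-dimethyl-1-(propan-2-yl)-8-(triethylsilyloxy)-2,3,3a,7,8,8a-hexahydroazulen-4(1H)-one | CC[Si](CC)(CC)O[C@H]1CC(C)=CC(=O)[C@@]2(C)CC[C@@](O)(C(C)C)[C@H]12
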